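**Retrosynthetic overview**

1. Numbering: lactone O1, C2 (C=O), C3, C4, C5; Ar = 3,4,5-trimethoxyphenyl. The last disconnection is C3–CH2Ar, made by trans-selective benzylation of the enolate of the (R)-4-(arylmethyl) lactone. It comes after ring closure because a carbene already carrying this group would lose a benzylic hydrogen by 1,2-shift.
2. The key disconnection is C3–C4, made as the lactone closes, by enantioselective intramolecular carbene C–H insertion of an acyclic, achiral 3-arylpropyl diazoacetate under a chiral dirhodium carboxamidate.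
3. Enabling feature: in the lactone ring, C4 is a CH flanked by C5H2–O1 and the benzylic CH2. Cut at C3–C4, it is the middle, unactivated methylene of an ArCH2–CH2–CH2–O chain, and the ester O1–C2(=O) holds the carbene carbon C3 in a 1,5 relation to it. Taking one of its two enantiotopic hydrogens therefore gives the bond, the ring and the C4 stereocentre in one operation.
4. The diazoacetate comes from the commercial arylpropanoic acid (reduction), bromoacetyl bromide and N,N'-ditosylhydrazine; both arenes are bought with their methoxy groups in place.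
5. Ring order: the lactone is the only ring formed (step 4). C4 is set by the catalyst in step 4, and C3 by C4 in step 5.

Key step: step 4

Assumption: the 4R catalyst is taken to give the R lactone, as expected for this ligand family with diazoacetates of 3-arylpropanols; should the sense be opposite, the 4S catalyst, made the same way from the enantiomeric ligand, is used in its place.
Remark: Rh2(4R-MPPIM)4 is dirhodium tetrakis[methyl (4R)-2-oxo-1-(3-phenylpropanoyl)imidazolidine-4-carboxylate] (divalent rhodium), obtained from Rh2(OAc)4 by ligand exchange.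

**Route**

Step 1
Reactants: 1 3-(3,4,5-trimethoxyphenyl)propanoic acid
Product: 2 3-(3,4,5-trimethoxyphenyl)propan-1-ol
Conditions: BH3·SMe2, THF, 0 °C to rt; then H2O
Reagents that add atoms: none
Why: Borane reduction of a carboxylic acid is chemoselective for CO2H and leaves the aryl methyl ethers untouched; no stereocentre is formed.

Step 2
Reactants: 2 3-(3,4,5-trimethoxyphenyl)propan-1-ol, 3 bromoacetyl bromide
Product: 4 3-(3,4,5-trimethoxyphenyl)propyl bromoacetate
Conditions: BrCH2COBr, NaHCO3, MeCN, 0 °C
Reagents that add atoms: bromoacetyl bromide (3), BrCC(=O)Br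
Why: O-Acylation of the primary alcohol by the acyl bromide (nucleophilic acyl substitution) is much faster than displacement of the alkyl bromide, and solid NaHCO3 takes up HBr without attacking the α-bromo ester.

Step 3
Reactants: 4 3-(3,4,5-trimethoxyphenyl)propyl bromoacetate
Product: 7 3-(3,4,5-trimethoxyphenyl)propyl diazoacetate, via N-alkyl ditosylhydrazide 5 (not isolated), via glyoxylate tosylhydrazone 6 (not isolated)
Conditions: TsNHNHTs, DBU, THF, 0 °C
Reagents that add atoms: N,N'-ditosylhydrazine, Cc1ccc(cc1)S(=O)(=O)NNS(=O)(=O)c1ccc(C)cc1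
Why: SN2 N-alkylation of the ditosylhydrazide anion by the bromoacetate, followed by two base-induced losses of sulfinate (the second a Bamford–Stevens-type fragmentation of the tosylhydrazone), should give the diazoacetate under conditions mild enough for a primary alkyl ester.

Step 4
Reactants: 7 3-(3,4,5-trimethoxyphenyl)propyl diazoacetate
Product: 8 (4R)-4-(3,4,5-trimethoxybenzyl)dihydrofuran-2(3H)-one
Conditions: Rh2(4R-MPPIM)4 (1 mol %), CH2Cl2, reflux, 7 added over 8 h
Reagents that add atoms: none
Why: The chiral dirhodium carboxamidate takes up the diazo carbon at a free axial site, N2 leaves, and the electrophilic rhodium-bound carbene at C3 inserts into a C4–H bond through a concerted three-centre transition state that forms C3–C4 and C3–H with retention at C4 and releases the catalyst. The closest known reaction type is the enantioselective intramolecular carbene C–H insertion of diazoacetates of primary 3-arylpropyl alcohols to 4-(arylmethyl) γ-butyrolactones with chiral dirhodium carboxamidates. The lactone closes as a five-membered ring by 1,5-insertion from the s-cis rotamer of the ester, the carbene carbon bonding to the second carbon beyond the ester oxygen. The C4 stereocentre is created from a prochiral methylene and is controlled by the catalyst alone: the 4R ester groups and N-acyl chains of the four imidazolidinone ligands flank the carbene so that only one enantiotopic C4–H bond can reach it with the arylmethyl residue turned away from the ligand wall, which is expected to give R. The step needs site selectivity for the unactivated C4 methylene over the oxygen-activated C5–H bonds (four-membered ring) and the benzylic C–H bonds (six-membered ring), and chemoselectivity against carbene dimerisation and attack on the electron-rich arene. The weakly electrophilic carboxamidate carbene, the preference for the five-membered transition state and the slow addition of 7 should secure both.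

Step 5
Reactants: 8 (4R)-4-(3,4,5-trimethoxybenzyl)dihydrofuran-2(3H)-one, 9 3,4,5-trimethoxybenzyl bromide
Product: 11 (−)-cubebininolide [(3R,4R)-3,4-bis(3,4,5-trimethoxybenzyl)dihydrofuran-2(3H)-one], via lithium enolate 10 (not isolated)
Conditions: LiN(SiMe3)2, THF, −78 °C; then 9, DMPU, −78 to −30 °C
Reagents that add atoms: 3,4,5-trimethoxybenzyl bromide (9), COc1cc(CBr)cc(OC)c1OC
Why: Kinetic deprotonation gives the planar lithium enolate, which is benzylated (SN2 enolate alkylation) on the face anti to the C4 arylmethyl group, so that C3 is set R and trans by 1,2-induction from C4, which is not acidic and stays untouched.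

**Compound list**

1 | 3-(3,4,5-trimethoxyphenyl)propanoic acid | COc1cc(CCC(=O)O)cc(OC)c1OC | starting material
2 | 3-(3,4,5-trimethoxyphenyl)propan-1-ol | COc1cc(CCCO)cc(OC)c1OC | intermediate
3 | bromoacetyl bromide | BrCC(=O)Br | starting material
4 | 3-(3,4,5-trimethoxyphenyl)propyl bromoacetate | COc1cc(CCCOC(=O)CBr)cc(OC)c1OC | intermediate
5 | 3-(3,4,5-trimethoxyphenyl)propyl 2-[1,2-bis(4-methylphenylsulfonyl)hydrazinyl]acetate (N-alkyl ditosylhydrazide) | COc1cc(CCCOC(=O)CN(NS(=O)(=O)c2ccc(C)cc2)S(=O)(=O)c2ccc(C)cc2)cc(OC)c1OC | intermediate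
6 | 3-(3,4,5-trimethoxyphenyl)propyl 2-[2-(4-methylphenylsulfonyl)hydrazinylidene]acetate (glyoxylate tosylhydrazone) | COc1cc(CCCOC(=O)C=NNS(=O)(=O)c2ccc(C)cc2)cc(OC)c1OC | intermediate
7 | 3-(3,4,5-trimethoxyphenyl)propyl diazoacetate | COc1cc(CCCOC(=O)C=[N+]=[N-])cc(OC)c1OC | intermediate
8 | (4R)-4-(3,4,5-trimethoxybenzyl)dihydrofuran-2(3H)-one | COc1cc(C[C@H]2COC(=O)C2)cc(OC)c1OC | intermediate
9 | 3,4,5-trimethoxybenzyl bromide | COc1cc(CBr)cc(OC)c1OC | starting material
10 | lithium enolate of 8, lithium (4R)-4-(3,4,5-trimethoxybenzyl)-4,5-dihydrofuran-2-olate | COc1cc(C[C@H]2COC([O-])=C2)cc(OC)c1OC.[Li+] | intermediate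
11 | (−)-cubebininolide, (3R,4R)-3,4-bis(3,4,5-trimethoxybenzyl)dihydrofuran-2(3H)-one | COc1cc(C[C@H]2COC(=O)[C@@H]2Cc2cc(OC)c(OC)c(OC)c2)cc(OC)c1OC | target

**Step count and risks**

Total steps: 5. Longest linear sequence: 5 steps (1 → 2 → 4 → 7 → 8 → 11).

Steps most likely to fail:

1. Step 4 (carbene C–H insertion). The carbene may insert at the wrong C–H bond (next to oxygen or at the benzylic position), dimerise, or discriminate poorly between the two enantiotopic C4 hydrogens with this electron-rich arene. The fallback sets out from acid 1 and returns to the route at lactone 8, with the stereocentre set by a chiral auxiliary instead of a catalyst. Acid 1 is activated as its pivaloyl mixed anhydride (t-BuCOCl, Et3N, THF) and coupled with lithiated (S)-4-benzyloxazolidin-2-one (n-BuLi, −78 °C) to give imide (4S)-4-benzyl-3-[3-(3,4,5-trimethoxyphenyl)propanoyl]oxazolidin-2-one F1. Its sodium Z-enolate (NaN(SiMe3)2, THF, −78 °C) is alkylated with tert-butyl bromoacetate on the face away from the auxiliary benzyl group to give (4S)-4-benzyl-3-[(2R)-2-(2-tert-butoxy-2-oxoethyl)-3-(3,4,5-trimethoxyphenyl)propanoyl]oxazolidin-2-one F2. LiBH4 (THF, H2O, 0 °C) removes the auxiliary reductively to give tert-butyl (3R)-3-(hydroxymethyl)-4-(3,4,5-trimethoxyphenyl)butanoate F3, and CF3CO2H in CH2Cl2 cleaves the tert-butyl ester and closes the lactone to 8.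

2. Step 5 (enolate benzylation). Proton exchange between product and enolate may lead to a second benzylation at C3 or to incomplete conversion. The fallback sets out from lactone 8 and returns at target 11, using an electrophile that can add only once. Enolate 10 is added to 3,4,5-trimethoxybenzaldehyde (THF, −78 °C) to give the 3,4-trans aldol adduct (3S,4R)-3-[hydroxy(3,4,5-trimethoxyphenyl)methyl]-4-(3,4,5-trimethoxybenzyl)dihydrofuran-2(3H)-one F4 as a mixture of carbinol epimers. Acetylation (Ac2O, pyridine, DMAP) gives (3S,4R)-3-[acetoxy(3,4,5-trimethoxyphenyl)methyl]-4-(3,4,5-trimethoxybenzyl)dihydrofuran-2(3H)-one F5. Hydrogenolysis of the benzylic C–O bond (H2, Pd/C, EtOAc) without strong acid, which would otherwise invite ring closure onto the second arene, removes the carbinol centre and gives 11.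

3. Step 3 (diazoacetate formation). The diazo ester may be lost by base-induced decomposition, or the sequence may stall at the tosylhydrazone stage. The fallback sets out from alcohol 2 and returns at diazoacetate 7, building the diazo group by diazo transfer instead. Acetoacetylation of 2 with 2,2,6-trimethyl-4H-1,3-dioxin-4-one (xylene, 140 °C) gives 3-(3,4,5-trimethoxyphenyl)propyl 3-oxobutanoate F6. Diazo transfer (4-acetamidobenzenesulfonyl azide, Et3N, MeCN) gives 3-(3,4,5-trimethoxyphenyl)propyl 2-diazo-3-oxobutanoate F7, and deacetylation with aqueous LiOH in MeCN gives 7.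

**Further compounds**

F1 | step 4 | (4S)-4-benzyl-3-[3-(3,4,5-trimethoxyphenyl)propanoyl]oxazolidin-2-one | COc1cc(CCC(=O)N2[C@@H](Cc3ccccc3)COC2=O)cc(OC)c1OC
F2 | step 4 | (4S)-4-benzyl-3-[(2R)-2-(2-tert-butoxy-2-oxoethyl)-3-(3,4,5-trimethoxyphenyl)propanoyl]oxazolidin-2-one | COc1cc(C[C@H](CC(=O)OC(C)(C)C)C(=O)N2[C@@H](Cc3ccccc3)COC2=O)cc(OC)c1OC
F3 | step 4 | tert-butyl (3R)-3-(hydroxymethyl)-4-(3,4,5-trimethoxyphenyl)butanoate | COc1cc(C[C@H](CC(=O)OC(C)(C)C)CO)cc(OC)c1OC
F4 | step 5 | (3S,4R)-3-[hydroxy(3,4,5-trimethoxyphenyl)methyl]-4-(3,4,5-trimethoxybenzyl)dihydrofuran-2(3H)-one, carbinol epimers | COc1cc(C[C@H]2COC(=O)[C@@H]2C(O)c2cc(OC)c(OC)c(OC)c2)cc(OC)c1OC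
F5 | step 5 | (3S,4R)-3-[acetoxy(3,4,5-trimethoxyphenyl)methyl]-4-(3,4,5-trimethoxybenzyl)dihydrofuran-2(3H)-one, carbinol epimers | COc1cc(C[C@H]2COC(=O)[C@@H]2C(OC(C)=O)c2cc(OC)c(OC)c(OC)c2)cc(OC)c1OC
F6 | step 3 | 3-(3,4,5-trimethoxyphenyl)propyl 3-oxobutanoate | COc1cc(CCCOC(=O)CC(C)=O)cc(OC)c1OC
F7 | step 3 | 3-(3,4,5-trimethoxyphenyl)propyl 2-diazo-3-oxobutanoate | COc1cc(CCCOC(=O)C(=[N+]=[N-])C(C)=O)cc(OC)c1OC
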